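**Strategy.** Everything rests on cutting ring C, the para-hydroxybenzyl ring, at its C1–C2 and C5–C6 bonds, back to a terminal aryl ynone and an oxygenated butadiene. The feature exploited is the 1,4-relationship in ring C between the phenolic oxygen on C4 and C1, the carbon joined through one bridging carbon to C2 of ring A (the dimethoxy ring whose C1 carries the CH2CH2 tether to ring B). One cycloaddition–aromatization closes ring C, fixes this para pattern and delivers the hydroxyl free, distinct from the ring A methyl ethers. The precursor is the ethynyl ketone 8 seated on C2 of ring A, with the ring B phenol held as a benzyl ether.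

Key step: step 5

Assumption: 3,5-dimethoxystyrene (1), 1-(benzyloxy)-3-bromobenzene (2), ethynylmagnesium bromide (6) and diene 9 are taken as catalogue compounds; because the benzyl ether is bought in place, the bibenzyl is made in one operation with no alkyne hydrogenation and no separate protection step.

Step 1
Reactants: 1 3,5-dimethoxystyrene; 2 1-(benzyloxy)-3-bromobenzene
Product: 4 1-(benzyloxy)-3-[2-(3,5-dimethoxyphenyl)ethyl]benzene, via alkylborane 3 (not isolated)
Conditions: 9-BBN, THF, 0 → 23 °C; then 2, PdCl2(dppf) (cat.), 3 M aq NaOH, 65 °C
Reagents that add atoms: none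
Why: Anti-Markovnikov hydroboration of the styrene with 9-BBN gives a primary alkylborane that should undergo B-alkyl Suzuki–Miyaura coupling with the aryl bromide, the dppf ligand suppressing β-hydride elimination and the benzyl ether being inert.

Step 2
Reactants: 4 1-(benzyloxy)-3-[2-(3,5-dimethoxyphenyl)ethyl]benzene
Product: 5 2-{2-[3-(benzyloxy)phenyl]ethyl}-4,6-dimethoxybenzaldehyde
Conditions: POCl3, DMF, 0 → 60 °C; then aq NaOAc
Reagents that add atoms: N,N-dimethylformamide, CN(C)C=O; water, O
Why: Vilsmeier–Haack formylation should attack only the doubly activated ring A and prefer C2 (equivalent to C6; para to one methoxy group and ortho to the other) over C4 between the two methoxy groups, as is usual for 5-alkylresorcinol dimethyl ethers, while the mono-alkoxy ring B is too weakly activated to react.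

Step 3
Reactants: 5 2-{2-[3-(benzyloxy)phenyl]ethyl}-4,6-dimethoxybenzaldehyde; 6 ethynylmagnesium bromide
Product: 7 1-(2-{2-[3-(benzyloxy)phenyl]ethyl}-4,6-dimethoxyphenyl)prop-2-yn-1-ol (racemic)
Conditions: THF, 0 → 23 °C; then aq NH4Cl
Reagents that add atoms: none
Why: Grignard 1,2-addition of the acetylide to the aldehyde should give the propargylic alcohol; its carbinol stereocenter is formed racemic without control and is erased in step 4.

Step 4
Reactants: 7 1-(2-{2-[3-(benzyloxy)phenyl]ethyl}-4,6-dimethoxyphenyl)prop-2-yn-1-ol (racemic)
Product: 8 1-(2-{2-[3-(benzyloxy)phenyl]ethyl}-4,6-dimethoxyphenyl)prop-2-yn-1-one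
Conditions: activated MnO2 (excess), CH2Cl2, 23 °C
Reagents that add atoms: none
Why: MnO2 oxidation of a benzylic, propargylic alcohol is neutral and heterogeneous, so the ynone should form without conjugate addition to the terminal alkyne and without touching the ethers.

Step 5
Reactants: 8 1-(2-{2-[3-(benzyloxy)phenyl]ethyl}-4,6-dimethoxyphenyl)prop-2-yn-1-one; 9 (E)-1-methoxy-3-(trimethylsilyloxy)buta-1,3-diene
Product: 11 (2-{2-[3-(benzyloxy)phenyl]ethyl}-4,6-dimethoxyphenyl)(4-hydroxyphenyl)methanone, via cycloadduct 10 (not isolated)
Conditions: 9 (2 equiv), toluene, 23 → 80 °C; then 1 M HCl, THF, 23 °C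
Reagents that add atoms: none
Why: The electron-rich diene 9 and the electron-poor alkyne of 8 should combine in an asynchronous, normal-electron-demand Diels–Alder reaction in which the unsubstituted CH2 terminus of 9 bonds to the terminal alkyne carbon (new C5–C6 bond) and the methoxy-bearing terminus bonds to the carbon next to the carbonyl (new C1–C2 bond), giving the 1,4-cyclohexadiene 10. The closest known reaction type is the cycloaddition of 1-alkoxy-3-siloxybutadienes with acetylenic ketones and esters, which furnishes para-acylphenols after loss of the alcohol. Ring C is closed as a six-membered carbocycle by intermolecular (4+2) annulation, and aqueous acid then cleaves the O–Si bond and expels methanol from the single sp3 CH–OMe carbon so that the ring aromatizes. No stereocenter survives, since the methoxy-bearing carbon of 10 is formed racemic and is flattened on aromatization. The selectivity required is regiochemical and is secured by the matched polarization of the partners (largest HOMO coefficient at the CH2 terminus of 9, largest LUMO coefficient at the terminal carbon of the ynone), which places the oxygen para to the acyl group; without a Lewis acid the ketone C=O should not compete as a heterodienophile. Because the carbonyl is twisted out of conjugation with the 2,6-disubstituted ring A, donation from the methoxy groups should not blunt the dienophile.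

Step 6
Reactants: 11 (2-{2-[3-(benzyloxy)phenyl]ethyl}-4,6-dimethoxyphenyl)(4-hydroxyphenyl)methanone
Product: 14 3-(2-{2-[(4-hydroxyphenyl)methyl]-3,5-dimethoxyphenyl}ethyl)phenol (target, gymconopin D), via phenol ketone 12 (not isolated), via diarylcarbinol 13 (not isolated)
Conditions: H2 (3 atm), 10% Pd/C, EtOH–AcOH, cat. HCl, 40 °C
Reagents that add atoms: none
Why: Catalytic hydrogenolysis should first cleave the aryl benzyl ether and then, under mild acid, reduce the diaryl ketone through the doubly benzylic carbinol, whose C–O bond is labilized by the para-hydroxy and the ortho/para-methoxy groups, to the CH2 bridge, while palladium at low pressure leaves the arenes and aryl methyl ethers intact.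

**Compound list**

1 | 3,5-dimethoxystyrene | C=Cc1cc(OC)cc(OC)c1 | starting material
2 | 1-(benzyloxy)-3-bromobenzene | Brc1cccc(OCc2ccccc2)c1 | starting material
3 | B-[2-(3,5-dimethoxyphenyl)ethyl]-9-borabicyclo[3.3.1]nonane | COc1cc(CCB2C3CCCC2CCC3)cc(OC)c1 | intermediate (not isolated)
4 | 1-(benzyloxy)-3-[2-(3,5-dimethoxyphenyl)ethyl]benzene | COc1cc(CCc2cccc(OCc3ccccc3)c2)cc(OC)c1 | intermediate
5 | 2-{2-[3-(benzyloxy)phenyl]ethyl}-4,6-dimethoxybenzaldehyde | COc1cc(CCc2cccc(OCc3ccccc3)c2)c(C=O)c(OC)c1 | intermediate
6 | ethynylmagnesium bromide | C#C[Mg]Br | starting material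
7 | 1-(2-{2-[3-(benzyloxy)phenyl]ethyl}-4,6-dimethoxyphenyl)prop-2-yn-1-ol (racemic) | COc1cc(CCc2cccc(OCc3ccccc3)c2)c(C(O)C#C)c(OC)c1 | intermediate
8 | 1-(2-{2-[3-(benzyloxy)phenyl]ethyl}-4,6-dimethoxyphenyl)prop-2-yn-1-one | COc1cc(CCc2cccc(OCc3ccccc3)c2)c(C(=O)C#C)c(OC)c1 | intermediate
9 | (E)-1-methoxy-3-(trimethylsilyloxy)buta-1,3-diene | CO/C=C/C(=C)O[Si](C)(C)C | starting material
10 | (2-{2-[3-(benzyloxy)phenyl]ethyl}-4,6-dimethoxyphenyl)[6-methoxy-4-(trimethylsilyloxy)cyclohexa-1,4-dien-1-yl]methanone (racemic) | COc1cc(CCc2cccc(OCc3ccccc3)c2)c(C(=O)C2=CCC(O[Si](C)(C)C)=CC2OC)c(OC)c1 | intermediate (not isolated)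
11 | (2-{2-[3-(benzyloxy)phenyl]ethyl}-4,6-dimethoxyphenyl)(4-hydroxyphenyl)methanone | COc1cc(CCc2cccc(OCc3ccccc3)c2)c(C(=O)c2ccc(O)cc2)c(OC)c1 | intermediate
12 | {2-[2-(3-hydroxyphenyl)ethyl]-4,6-dimethoxyphenyl}(4-hydroxyphenyl)methanone | COc1cc(CCc2cccc(O)c2)c(C(=O)c2ccc(O)cc2)c(OC)c1 | intermediate (not isolated)
13 | 3-(2-{2-[hydroxy(4-hydroxyphenyl)methyl]-3,5-dimethoxyphenyl}ethyl)phenol (racemic) | COc1cc(CCc2cccc(O)c2)c(C(O)c2ccc(O)cc2)c(OC)c1 | intermediate (not isolated)
14 | 3-(2-{2-[(4-hydroxyphenyl)methyl]-3,5-dimethoxyphenyl}ethyl)phenol (gymconopin D) | COc1cc(CCc2cccc(O)c2)c(Cc2ccc(O)cc2)c(OC)c1 | target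

**Total step count:** 6 steps. **Longest linear sequence:** 6 steps (from 1 or 2 to 14).

**Steps most likely to fail**

1. Step 5 (key step). The moisture- and acid-sensitive diene may be lost by desilylation, or the terminal ynone by oligomerization or conjugate addition, faster than the cycloaddition proceeds; aromatization of the adduct may also be incomplete. The fallback buys ring C instead of building it. It sets out from aldehyde 5: addition of 4-(benzyloxy)phenylmagnesium bromide (THF, 0 °C, then aq NH4Cl) should give the diarylcarbinol (2-{2-[3-(benzyloxy)phenyl]ethyl}-4,6-dimethoxyphenyl)[4-(benzyloxy)phenyl]methanol F1. Hydrogenolysis of F1 (H2, Pd/C, EtOH–AcOH) should remove both benzyl ethers and the doubly benzylic hydroxyl, coming back to the route at target 14.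

2. Step 6. The reduction may stall at the ketone or carbinol stage, because the carbonyl is hindered and deactivated by the para-hydroxyl. Alternatively, the acid may ionize the carbinol and let the resulting diarylmethyl cation cyclize onto ring B. The fallback separates the two events and replaces surface hydrogenolysis of the C=O by ionic hydrogenation. It sets out from 11: neutral hydrogenolysis (H2, Pd/C, EtOAc, 23 °C) should remove only the benzyl group and give the phenol ketone 12, now isolated. Treatment of 12 with excess Et3SiH in TFA–CH2Cl2 at 0 °C should deoxygenate the electron-rich diaryl ketone, the excess silane capturing the cation before it can cyclize, and return to the route at target 14. No new compound is made.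

3. Step 2. Formylation may occur partly at C4 of ring A, between the two methoxy groups, eroding the regiochemical purity on which the position of the bridge depends. The fallback installs the carbon by halogenation and metalation instead of direct electrophilic formylation. It sets out from 4: bromination with NBS (MeCN, 0 °C), which for 5-alkylresorcinol dimethyl ethers goes para to a methoxy group, should give 1-{2-[3-(benzyloxy)phenyl]ethyl}-2-bromo-3,5-dimethoxybenzene F2, purified at this stage. Bromine–lithium exchange (n-BuLi, THF, −78 °C) and quenching with DMF, then water, should return to the route at aldehyde 5.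

**Further compounds**

F1 | step 5 | (2-{2-[3-(benzyloxy)phenyl]ethyl}-4,6-dimethoxyphenyl)[4-(benzyloxy)phenyl]methanol (racemic) | COc1cc(CCc2cccc(OCc3ccccc3)c2)c(C(O)c2ccc(OCc3ccccc3)cc2)c(OC)c1
F0 | step 6 | none | none
F2 | step 2 | 1-{2-[3-(benzyloxy)phenyl]ethyl}-2-bromo-3,5-dimethoxybenzene | COc1cc(CCc2cccc(OCc3ccccc3)c2)c(Br)c(OC)c1
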